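A direct plan would start from 3,5-dibromoaniline A1, methylate it on nitrogen to 3,5-dibromo-N-methylaniline A2 and acylate this to the α,α-dibromoacetanilide A3. It would then close the pyrrole ring at C3–C3a by a Stollé-type Friedel–Crafts alkylation to the 3-bromooxindole A4 and convert the lactam into the 2,3-dibromoindole with POBr3.
The ring closure would be the weakest step: the ring carbon that must attack is deactivated by two bromines and the electrophile is an α-carbonyl cation, so an AlBr3 melt would be needed, in which bromine migration and N-demethylation would compete.
The deoxybromination would come next: A4 is a labile benzylic α-bromolactam that would have to survive hot POBr3 without reduction, dimerisation or exchange at C3.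
The N-methylation and N-acylation would spend two steps on a weakly nucleophilic aniline only to attach two carbons.

**Strategy.** The route rests on a benzannulation of a pyrrole: the benzene ring (C3a, C4, C5, C6, C7, C7a) is made from the C4=C5 bond (pyrrole numbering) of 2,3,5-tribromo-1-methylpyrrole and the diene of 3,5-dibromo-2-pyrone. One thermal operation forms C7–C7a and C3a–C4 by cycloaddition and aromatises the ring by loss of HBr and CO2. It exploits the Br–H–Br–H sequence C4–C7, which is C3–C6 of the pyrone, and the 2,3-dibromo-N-methylpyrrole half, which the tribromopyrrole carries in, its third bromine being the leaving group. All four bromines thus arrive in place: no deactivated arene attacks as a nucleophile, no lactam is deoxybrominated, and no aniline is alkylated or acylated.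

Key step: step 3

Remark: the target is achiral; indole numbering is used for the ring atoms of 8, 9 and 10, pyrrole numbering for 7 and pyrone numbering for 3.

**Step 1**
Reactants: 1 coumalic acid
Product: 3 3,5-dibromo-2H-pyran-2-one, via 5-bromo-2H-pyran-2-one 2 (not isolated)
Conditions: NBS (2.4 equiv), LiOAc (20 mol %), MeCN–H2O (9:1), rt, 24–48 h
Reagents that add atoms: N-bromosuccinimide, O=C1CCC(=O)N1Br
Why: Catalytic Hunsdiecker-type bromodecarboxylation followed by electrophilic bromination: acetate-assisted ipso-attack of electrophilic bromine at C5, the β-carbon of the ring enol ether, should expel CO2 to give 2, and a second equivalent of NBS should brominate C3, the terminus of the dienol ether, a sequence known for this very acid.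

**Step 2**
Reactants: 4 1-methyl-1H-pyrrole
Product: 7 2,3,5-tribromo-1-methyl-1H-pyrrole, via 2-bromo-1-methyl-1H-pyrrole 5 (not isolated), via 2,5-dibromo-1-methyl-1H-pyrrole 6 (not isolated)
Conditions: NBS (3.0 equiv), THF, −78 °C → rt, 4 h, dark; filtration through basic Al2O3
Reagents that add atoms: N-bromosuccinimide, O=C1CCC(=O)N1Br
Why: Electrophilic aromatic bromination of a π-excessive heteroarene: NBS should substitute the two α-positions first and then one β-position, so that three equivalents at low temperature stop at the 2,3,5-tribromide, which keeps the single C4–H and the C5 bromine that step 3 needs.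

**Step 3**
Reactants: 3 3,5-dibromo-2H-pyran-2-one; 7 2,3,5-tribromo-1-methyl-1H-pyrrole
Product: 10 2,3,4,6-tetrabromo-1-methyl-1H-indole, via cycloadduct lactone 8 (not isolated), via bridged pyrrole lactone 9 (not isolated)
Conditions: 3 (1.5 equiv), 7 (1.0 equiv), Na2CO3 (2 equiv, powdered), chlorobenzene, sealed tube, 140 °C, dark, 24–48 h
Reagents that add atoms: none
Why: Proposed new method: the C4=C5 bond of 7 should add across C3 and C6 of the electron-poor diene 3 in an inverse-electron-demand Diels–Alder reaction to lactone 8, in which the α-bromoamine C7a–Br bond ionises and the C3a proton is lost to re-form the pyrrole in 9, and 9 should then expel CO2 by retro-Diels–Alder reaction, which makes the new ring aromatic. The closest known reactions are the thermal cycloaddition with CO2 and HCl extrusion of 2-pyrones with 3-chloroindoles, which gives carbazoles, and the cycloadditions of 3 itself with alkynes and enol ethers, which give bromoarenes; a halopyrrole as the two-carbon partner is the new element. The benzene ring (C3a, C4, C5, C6, C7, C7a) closes by an intermolecular (4+2) cycloaddition that makes C7–C7a and C3a–C4 at once, and it becomes aromatic by the two eliminations, not by an oxidant. The sp3 centres formed in 8 and 9 are all erased, so the step needs no stereocontrol. It needs regioselectivity: the largest HOMO coefficient of the pyrrole lies on the α-carbon C5 and the largest LUMO coefficient of the pyrone on C6, the same pairing that places the nucleophilic carbon of enol ethers on C6 of 3 and C3 of 3-chloroindoles on C6 of coumalates, and the reversed orientation would have to join the two bromine-bearing carbons C5 of 7 and C3 of 3, so nitrogen should end up next to C7–H and C3a next to C4–Br. It also needs the right double bond of 7 and no substitution chemistry, which the substrate secures because C2=C3 is tetrasubstituted and because the attacking α-carbon carries bromine in place of hydrogen, so that the first-formed adduct can only close, revert or lose HBr in the productive sense, while Na2CO3 takes up the HBr that would otherwise degrade the bromopyrrole.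

**Compound list**
1 | coumalic acid (2-oxo-2H-pyran-5-carboxylic acid) | O=C1C=CC(C(=O)O)=CO1 | starting material
2 | 5-bromo-2H-pyran-2-one | O=C1C=CC(Br)=CO1 | intermediate (not isolated)
3 | 3,5-dibromo-2H-pyran-2-one | O=C1OC=C(Br)C=C1Br | intermediate
4 | 1-methyl-1H-pyrrole | Cn1cccc1 | starting material
5 | 2-bromo-1-methyl-1H-pyrrole | Cn1cccc1Br | intermediate (not isolated)
6 | 2,5-dibromo-1-methyl-1H-pyrrole | Cn1c(Br)ccc1Br | intermediate (not isolated)
7 | 2,3,5-tribromo-1-methyl-1H-pyrrole | Cn1c(Br)cc(Br)c1Br | intermediate
8 | 2,3,4,6,7a-pentabromo-1-methyl-3a,4,7,7a-tetrahydro-1H-4,7-(epoxymethano)indol-9-one (cycloadduct lactone; bridge oxygen on C7, carbonyl carbon on C4; racemic, endo/exo mixture) | CN1C(Br)=C(Br)C2C1(Br)C3OC(=O)C2(Br)C=C3Br | intermediate (not isolated)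
9 | 2,3,4,6-tetrabromo-1-methyl-4,7-dihydro-1H-4,7-(epoxymethano)indol-9-one (bridged pyrrole lactone; bridge oxygen on C7, carbonyl carbon on C4; racemic) | Cn1c(Br)c(Br)c2c1C3OC(=O)C2(Br)C=C3Br | intermediate (not isolated)
10 | 2,3,4,6-tetrabromo-1-methyl-1H-indole (achiral) | Cn1c(Br)c(Br)c2c(Br)cc(Br)cc21 | target

Total step count: 3
Longest linear sequence: 2 steps (1 → 3 → 10 or 4 → 7 → 10; the route is convergent)

**Steps most likely to fail**

Step 3 (key step). The aromatic C4=C5 bond of 7 may fail to add because dearomatisation makes the first bond reversible. The partners may also combine in the reversed orientation, or the pyrone may be lost to self-cycloaddition at the temperature required. The fallback uses known chemistry only and gives up the benzannulation. It sets out from no numbered compound of the route but from commercial 1,5-dibromo-2-methyl-3-nitrobenzene F1 and comes back to the route at the target, compound 10. Leimgruber–Batcho condensation with N,N-dimethylformamide dimethyl acetal (DMF, 110 °C) would give the enamine (E)-2-(2,4-dibromo-6-nitrophenyl)-N,N-dimethylethen-1-amine F2. Reduction of the nitro group with iron powder in acetic acid would close the ring to 4,6-dibromo-1H-indole F3, without touching the aryl bromides. NaH and MeI in DMF would give 4,6-dibromo-1-methyl-1H-indole F4. Two equivalents of NBS in THF would then brominate C3 to 3,4,6-tribromo-1-methyl-1H-indole F5 in the flask, and then C2 to give 10.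

Step 2. Bromination may not stop cleanly at the tribromide, and the acid-sensitive product may isomerise or polymerise on isolation. The fallback sets out from compound 4 and comes back at compound 9. Exhaustive bromination (NBS, 4 equiv, THF) would give the stable 2,3,4,5-tetrabromo-1-methyl-1H-pyrrole F6. Bromine–lithium exchange at an α-position (n-BuLi, THF, −78 °C) would give (3,4,5-tribromo-1-methyl-1H-pyrrol-2-yl)lithium F7, and methanol would protonate it to 2,3,4-tribromo-1-methyl-1H-pyrrole F8. This regioisomer would enter the cycloaddition with 3 in place of 7 under the conditions of step 3. Its unsubstituted α-carbon, the most nucleophilic and least hindered ring carbon, would bond to C6 of the pyrone. The 2,3,3a,4,6-pentabromo cycloadduct lactone F9 would lose the allylic bromine from C3a together with the C7a proton, and the sequence would rejoin the route at 9.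

Step 1. The bromodecarboxylation may stop after the first bromine, or the pyrone ring may open in the aqueous medium. The fallback separates decarboxylation from bromination: it sets out from compound 1 and comes back at compound 3. Passing the vapour of 1 over hot copper (Cu turnings, about 650 °C, reduced pressure) would give 2H-pyran-2-one F10 by protodecarboxylation. Bromination with Br2 in CH2Cl2 followed by Et3N would give 3-bromo-2H-pyran-2-one F11, and a second round of the same treatment would give 3.

**Further compounds**
F1 | step 3 | 1,5-dibromo-2-methyl-3-nitrobenzene | Cc1c(Br)cc(Br)cc1[N+](=O)[O-]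
F2 | step 3 | (E)-2-(2,4-dibromo-6-nitrophenyl)-N,N-dimethylethen-1-amine | CN(C)/C=C/c1c(Br)cc(Br)cc1[N+](=O)[O-]
F3 | step 3 | 4,6-dibromo-1H-indole | Brc1cc(Br)c2cc[nH]c2c1
F4 | step 3 | 4,6-dibromo-1-methyl-1H-indole | Cn1ccc2c(Br)cc(Br)cc21
F5 | step 3 | 3,4,6-tribromo-1-methyl-1H-indole | Cn1cc(Br)c2c(Br)cc(Br)cc21
F6 | step 2 | 2,3,4,5-tetrabromo-1-methyl-1H-pyrrole | Cn1c(Br)c(Br)c(Br)c1Br
F7 | step 2 | (3,4,5-tribromo-1-methyl-1H-pyrrol-2-yl)lithium | [Li]c1c(Br)c(Br)c(Br)n1C
F8 | step 2 | 2,3,4-tribromo-1-methyl-1H-pyrrole | Cn1cc(Br)c(Br)c1Br
F9 | step 2 | 2,3,3a,4,6-pentabromo-1-methyl-3a,4,7,7a-tetrahydro-1H-4,7-(epoxymethano)indol-9-one (cycloadduct lactone of F8 and 3; bridge oxygen on C7, carbonyl carbon on C4; racemic, endo/exo mixture) | CN1C(Br)=C(Br)C2(Br)C1C3OC(=O)C2(Br)C=C3Br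
F10 | step 1 | 2H-pyran-2-one | O=C1C=CC=CO1
F11 | step 1 | 3-bromo-2H-pyran-2-one | O=C1OC=CC=C1Br
A1 | direct plan | 3,5-dibromoaniline | Nc1cc(Br)cc(Br)c1
A2 | direct plan | 3,5-dibromo-N-methylaniline | CNc1cc(Br)cc(Br)c1
A3 | direct plan | 2,2-dibromo-N-(3,5-dibromophenyl)-N-methylacetamide | CN(C(=O)C(Br)Br)c1cc(Br)cc(Br)c1
A4 | direct plan | 3,4,6-tribromo-1-methylindolin-2-one (racemic) | CN1C(=O)C(Br)c2c(Br)cc(Br)cc21
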